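All runs were computed from invented constants; the scatter is artificial.

Thursday's run stood at 2.00 h with 11.4% of the whole charge as starting material and 2.5% as ring, though 50.0% had gone in. So 36.1% stood unread, a remainder that I took to feed ring through a slow closing, the rate-limiting step on the way to ring.

| setting | Thursday's | Saturday's | Monday's | gamma | eta |
|---|---|---|---|---|---|
| starting material | 20 mM (in portions, 2) | 20 mM (in portions, 2) | 40 mM (in portions, 2) | 20 mM | 20 mM (in portions, 2) |
| activator | 18 mM | 18 mM | 18 mM | 18.0 mM | 18.0 mM |
| protic impurity | 0.20 mM | 0.80 mM | 0.40 mM | 0.400 mM | 0.400 mM |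
| temperature | 65 °C | 76 °C | 65 °C | 70 °C | 70 °C |
| remark | run made earlier; portions every 3.0 h | run made earlier; portions every 3.0 h | run made earlier; portions every 3.0 h | everything together at the start | the portions of starting material follow each other after 3.0 h, the first at the start |
| time |  |  |  | 10 h | 10 h |

- Thursday's (time / h: ring / %, starting material / %): 0.667: 0, 24.9; 2.00: 2.5, 11.4; 4.00: 8.7, 32.4; 5.00: 14.9, 22.2; 8.00: 23.9, 13.7; 10.0: 32.7, 6.9
- Saturday's (time / h: ring / %, starting material / %): 1.50: 7.9, 3.1; 3.00: 18.1, 0; 5.00: 33.5, 14.9; 6.00: 44.5, 10.2; 8.00: 55.7, 6.7; 10.0: 62.3, 5.0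
- Monday's (time / h: ring / %, starting material / %): 2.00: 5.4, 14.6; 4.00: 4.7, 50.5; 6.00: 11.5, 45.0; 8.00: 14.8, 39.9; 10.0: 16.3, 37.9

(each reading ± 1 percentage point)

- what was read earlier has a scatter of 1 percentage point, one standard deviation
- a reading or a percentage of ring counts all its forms, free or not

- which of the two ends with the higher amount of ring, in percent of the starting material charged ("neither" if they lie within 2 percentage points) (gamma / eta / neither)
- ring at the end, in percent of the starting material charged, gamma
- ring at the end, in percent of the starting material charged, eta

I read two rows of Thursday's table, 5.00 h and 10.0 h, when both portions were in. The remainder held nearly steady, 62.9% and then 60.4%, while ring gained 18 percentage points. Ring gained per hour over the mean remainder gave a closing constant of 0.0577 h⁻¹.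

Saturday's same rows told another story: the remainder fell from 51.6% to 32.7%, and the constant read 0.137 h⁻¹, faster. Saturday's differed from Thursday's in protic impurity as well as in temperature, so what follows was a rough step. The temperature of gamma and eta lies a fraction 0.455 of the way between, so interpolating the logarithm gave my estimate of 0.0854 h⁻¹.

Eta's recipe lies between those two runs, and the same interpolation of their final rings gave eta 43.8%. I computed gamma as a correction. Counting each portion as closing from its arrival at that constant, I had eta's late half close for a time shorter by 3.0 h, so the late-portion gap, that half times the difference between exp(−k(t−tp)) and exp(−kt), was 6.2 points, above the margin. That put gamma at 50.0%. Monday's flask, with twice Thursday's charge and twice its protic impurity, ended at half Thursday's percentage, so I took my gap for gamma as a high figure.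

The forecast parted from me on the verdict: 45% for gamma, 44% for eta, so neither, since the effects "roughly cancel".

Gamma ended at 49.6% and eta at 45.1%, so gamma led.

    activator + ring ⇌ idle adduct, settled at all times (K = 43.8 L mol⁻¹, ΔH = 3.00 kJ mol⁻¹)
    starting material + protic impurity → quenched substrate (k = 0.714 L mol⁻¹ s⁻¹, Ea = 45.0 kJ mol⁻¹)
    starting material + activated form → open dimer (k = 0.00203 L mol⁻¹ s⁻¹, Ea = 74.0 kJ mol⁻¹)
    starting material + activator → activated form (k = 0.0246 L mol⁻¹ s⁻¹, Ea = 62.0 kJ mol⁻¹)
    activated form → ring (k = 3.45 × 10⁻⁵ s⁻¹, Ea = 103 kJ mol⁻¹)
    (constants at 70 °C)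

Gamma's lead of 4.5 points stands against my gap of 6.2 points, and its main reason is the way the starting material goes in: fed in eta's way, gamma falls from 49.6% to 45.1%. Left ten times as long, the same gap formula gives 0.0028 points, and the flasks lie within the margin, though with eta ahead, gamma at 76.6% and eta at 77.9%.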